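## Structural features

The target 16, cyclointegrin, is an achiral tetracyclic flavone. Ring A is a phloroglucinol-type benzene ring (5-OH, 7-OMe) fused to the γ-pyrone ring C, and ring B is a resorcinol-type ring bonded through C1' to C2. Ring D is an eight-membered cyclic ether made of C2, C3, two methylene carbons, the quaternary CMe2 carbon, the ether oxygen, C2' and C1'; it shares the C2=C3 bond with ring C and the C1'–C2' bond with ring B. There is no stereocentre and no stereogenic double bond, so nothing has to be set or guarded against scrambling. The fragile groups are the tertiary alkyl aryl ether at C2' (it ionises in acid and reopens ring D), the electrophilic pyrone carbon C2 (open to alkoxides and amines), and the two free phenols, which must be kept distinct from the 7-methyl ether. The real difficulty is the medium ring, closed against entropy and transannular strain, together with a tertiary alkoxy group placed ortho to the C2–C1' bond. The key step uses the 1,3-relationship of the ring B oxygens: C2'–C3'–C4'–C5' with their two oxygens form a 1-alkoxy-3-silyloxybutadiene already tied through O–CMe2–CH2–CH2 to C3, and C1'–C6' is an ethynyl group on C2, so that one [4+2] cycloaddition followed by loss of two hydrogens makes ring B and ring D together.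

## Logic of the disconnections

16 from 15 from 14. The O5–CH2Ph and O4'–Si bonds are cut last. Both phenols must be masked throughout, and the two groups come off under neutral or buffered conditions that leave the tertiary ether of ring D alone. The demand is that the hydrogenolysis does not touch the pyrone double bond and that the fluoride step is not basic enough to harm the pyrone.

14 from 13 from 12. Adding two hydrogens to ring B of 14 (at C2' and C5') gives 13, in which C1'–C2' and C5'–C6' are the two σ bonds of a [4+2] adduct. Cutting them opens ring B and ring D at once and leaves 12, in which the chromone carries an ethynyl group on C2 and an acyclic dienyl ether chain on C3. This is the largest simplification of the plan: two rings and the whole medium-ring problem are traded for an acyclic tether. The forward step must cyclise through an eight-membered tether ring and must dehydrogenate 13 before it loses its C2' alkoxide.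

12 from 11. The O–Si bond of the silyl enol ether is cut, giving the methyl ketone 11. The diene is too labile to carry through several steps, so it is made immediately before use. The forward step must silylate the only enolisable position without disturbing the (E)-enol ether or the alkyne.

11 from 9 and 10. The O–CH= bond of the vinylogous ester is cut, giving the tertiary alcohol 9 and the C4 building block 10. This brings in all four diene carbons in one step from a bought reagent. The demand is conjugate addition of a hindered alcohol to 10 in the presence of a second, weaker acceptor (the ethynylpyrone). The enone is installed only after the alkyne because the two preceding steps would destroy it: SeO2 attacks methyl ketones, and methanolic carbonate exchanges β-alkoxy enones.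

9 from 8 from 7. The terminal alkyne carbon is removed (C≡C back to CH=O), then the aldehyde oxygen (CHO back to CH3). The ethynyl group is thus traced to the C2 methyl group that the pyrone synthesis delivers for free. The demands are a homologation mild enough for the pyrone and an oxidation that picks the vinylogously activated methyl group.

7 from 6. The C–O bond of the tertiary alcohol is cut, giving the prenyl compound 6. The forward hydration must be Markovnikov and must leave the pyrone double bond alone. It is placed before the SeO2 step on purpose, since a prenyl group would itself undergo allylic oxidation.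

6 from 5. O1–C2 and C2–C3 are cut, which removes ring C and the two-carbon unit C2–CH3 and leaves the o-hydroxyaryl ketone 5. The forward annulation must acylate the α-carbon once and cyclise; the single α-substituent of 5 guarantees mono-acylation and becomes the C3 side chain.

5 from 4 from 2 and 3. The bond between the ketone α-carbon and the allylic CH2 is cut, giving the acetophenone 2 and 3. The forward alkylation must occur at the enolate carbon of dianion 4 and not at the phenoxide oxygen or the ring.

2 from 1. One O–CH2Ph bond is cut. The two hydroxyls of 1 are equivalent, so the forward mono-benzylation needs only stoichiometric control, and the untouched hydroxyl later becomes O1.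

## Other disconnections considered

Alternative 1: The cut removes the C2–C3 bond of ring C and the CH2–CH2 bond of the tether and, read backwards, restores a bond that 16 does not have, so that ring D contracts to a six-membered chromanone.
- Forward key step: the enamine 1-[7-(benzyloxy)-2,2-dimethyl-2H-chromen-4-yl]pyrrolidine A2 and the ethynyl ketone 1-[2,6-bis(benzyloxy)-4-methoxyphenyl]prop-2-yn-1-one A3 would combine in a stepwise [2+2] cycloaddition. The fused aminocyclobutene would then open (4π electrocyclic) with cleavage of the old chromanone C3–C4 bond to give the eight-membered dienaminone [9-(benzyloxy)-2,2-dimethyl-6-(pyrrolidin-1-yl)-2H-1-benzoxocin-5-yl][2,6-bis(benzyloxy)-4-methoxyphenyl]methanone A1. Saturation of the cis CH=CH bond of A1 with hydrogenolysis of the three benzyl ethers, then addition–elimination of a ring A phenol at the amine-bearing carbon, would complete 16.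
- In its favour: ring D arises by two-carbon expansion of an easily made six-membered ring, so no end-to-end medium-ring closure is needed. The arene precursors of A2 and A3 are bought, and the symmetric ring A removes any regiochemical question in closing ring C.
- Against it here: the β-carbon of A2 sits next to the quaternary CMe2 centre and is conjugated with an aryl ring, so it is hindered and only moderately nucleophilic. With the terminal ynone A3 the zwitterion can collapse by proton transfer to the open-chain Michael adduct instead of closing to the cyclobutene. The hydrogenation of A1 must also spare the push–pull enaminone.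
- Comparison: on structure the alternative is the better plan for ring D (ring expansion instead of a medium-ring cycloaddition). On mechanism the chosen plan has the more dependable regiochemistry, which the tether enforces, but the more fragile intermediate (13). On step economy the alternative is better (about seven steps with a longest linear sequence of about five, against eleven). The end games are equal at two operations after the key step.

Alternative 2: The cut removes C4a–C5 of ring A and O1–C2 of ring C, so that ring A unravels into a linear polyketide chain on the carbon next to the ketone of a ring B–ring D benzoxocinone.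
- Forward key step: Mg(OMe)2 would fold methyl 7-[9-(benzyloxy)-2,2-dimethyl-6-oxo-3,4,5,6-tetrahydro-2H-1-benzoxocin-5-yl]-3,5,7-trioxoheptanoate A5. The methylene between two ketones attacks the ester carbon to close ring A as an acylphloroglucinol, and acidic work-up lets a ring A hydroxyl condense with the ring D ketone to close ring C, giving 4'-O-benzyl-7-O-demethylcyclointegrin A4. Selective 7-O-methylation of A4 and hydrogenolysis would follow.
- In its favour: two rings form in one operation, no oxidant is needed, and the ring B oxygen pattern is secure from the start. The two phloroglucinol hydroxyls that could close ring C are equivalent.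
- Against it here: A5 is a branched tetracarbonyl compound with several competing fates (aldol-type closure to a resorcylate, O-cyclisation to a 4-pyranone, retro-Claisen cleavage at the branched diketone). It has to be assembled by polyanion acylation of 9-(benzyloxy)-2,2-dimethyl-3,4,5,6-tetrahydro-2H-1-benzoxocin-6-one A6. A6 itself contains the eight-membered ring, so the hardest problem is moved rather than solved, and a 5-OH/7-OH differentiation is added at the stage of A4.
- Comparison: on structure the chosen plan is better, because it makes the medium ring in its key step instead of presupposing it. On mechanism the alternative is the equal of the chosen plan in having one delicate cascade, and it is better in avoiding an elimination-prone intermediate. On step economy the two are about equal (roughly ten steps once A6 and the chain are counted), and the end games are equal at two steps.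

Alternative 3: The cut removes C4a–C4 and C4–C3, taking the carbonyl carbon out as a one-carbon unit between a ring A aryl iodide and the benzoxocinone A6.
- Forward key step: Pd(dba)2 with Xantphos and base would join A6, carbon monoxide A9 and 1,3-bis(benzyloxy)-2-iodo-5-methoxybenzene A8. Oxidative addition of zerovalent palladium into the C–I bond of A8, insertion of A9 and coupling of the aroyl–palladium with the ketone enolate of A6 would give the 1,3-diketone 5-[2,6-bis(benzyloxy)-4-methoxybenzoyl]-9-(benzyloxy)-2,2-dimethyl-3,4,5,6-tetrahydro-2H-1-benzoxocin-6-one A7. Hydrogenolysis of the three benzyl ethers of A7 and mild acid cyclodehydration would then give 16.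
- In its favour: it is the most convergent of the plans, it rests on a known reaction class (carbonylative α-arylation of ketones), and the methylation pattern is carried in from A8, so no selective methylation is needed.
- Against it here: A8 is very electron-rich and substituted at both ortho positions, so the aroyl–palladium is hindered and O-acylation, direct arylation or decarbonylation may compete. The acidic product A7 can tie up base and catalyst. A6 again has to be made first, with the medium ring closed by less favourable means.
- Comparison: on step economy and on the end game the alternative is the better plan (possibly one or two steps after the key step and about seven or eight in all, provided A6 is reached in five or fewer). On mechanism it is the equal of the chosen plan in resting on a precedented reaction type used at its steric limit. On structure the chosen plan is better, since it alone addresses ring D directly.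

Key step: step 9

## Route

Assumption: 1 is taken as a catalogue compound. The benzyl and tert-butyldimethylsilyl groups are kept as the protecting groups of 12 and 14. The precursor design is tightened only in the order of operations (hydration before oxidation, alkyne before enone) and in the buffered, acid-free and amine-free handling of 12 and 13.

Step 1
Reactants: 1 1-(2,6-dihydroxy-4-methoxyphenyl)ethan-1-one
Product: 2 1-[2-(benzyloxy)-6-hydroxy-4-methoxyphenyl]ethan-1-one
Conditions: BnBr (1.05 equiv), K2CO3 (1.2 equiv), acetone, reflux
Reagents that add atoms: benzyl bromide, BrCc1ccccc1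
Why: Williamson etherification of one of two equivalent phenols; after the first alkylation the remaining hydroxyl is locked in a strong hydrogen bond to the ketone, so a second benzylation should be slow with near-stoichiometric halide.

Step 2
Reactants: 2 1-[2-(benzyloxy)-6-hydroxy-4-methoxyphenyl]ethan-1-one; 3 1-bromo-3-methylbut-2-ene (prenyl bromide)
Product: 5 1-[2-(benzyloxy)-6-hydroxy-4-methoxyphenyl]-5-methylhex-4-en-1-one, via dilithium dianion 4 (not isolated)
Conditions: LiN(iPr)2 (2.2 equiv), THF, −78 → 0 °C; then 3 (1.05 equiv), −78 → −20 °C; aq NH4Cl
Reagents that add atoms: none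
Why: Two equivalents of LiN(iPr)2 should remove the phenolic proton and one α-proton to give dianion 4, whose enolate carbon is its most nucleophilic site; SN2 attack on the primary allylic carbon of 3 gives the ω-prenyl ketone (enolate C-alkylation), the lithium phenoxide staying inert at low temperature.

Step 3
Reactants: 5 1-[2-(benzyloxy)-6-hydroxy-4-methoxyphenyl]-5-methylhex-4-en-1-one
Product: 6 5-(benzyloxy)-7-methoxy-2-methyl-3-(3-methylbut-2-en-1-yl)-4H-chromen-4-one
Conditions: Ac2O, NaOAc, 140 °C
Reagents that add atoms: acetic anhydride, CC(=O)OC(C)=O
Why: Kostanecki–Robinson annulation: O-acetylation, acetyl transfer to the ketone α-carbon through the enolate and cyclodehydration of the resulting 1,3-diketone by the phenol build ring C with the acetyl methyl at C2 and the prenylated α-carbon as C3; a ketone with one α-substituent cannot be acylated twice, and the benzyl ether and the trisubstituted alkene are inert to acetate.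

Step 4
Reactants: 6 5-(benzyloxy)-7-methoxy-2-methyl-3-(3-methylbut-2-en-1-yl)-4H-chromen-4-one
Product: 7 5-(benzyloxy)-3-(3-hydroxy-3-methylbutyl)-7-methoxy-2-methyl-4H-chromen-4-one
Conditions: Co(acac)2 (20 mol %), PhSiH3 (2.5 equiv), O2 (1 atm), THF, rt; aq Na2S2O3
Reagents that add atoms: dioxygen, O=O
Why: Mukaiyama hydration: a cobalt hydride formed from the divalent cobalt salt, silane and O2 transfers a hydrogen atom to the less substituted alkene carbon, the tertiary radical is trapped by O2 and the peroxide is reduced by the silane, so the Markovnikov tertiary alcohol should result; the tetrasubstituted, electron-poor C2=C3 bond and the benzyl ether do not react.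

Step 5
Reactants: 7 5-(benzyloxy)-3-(3-hydroxy-3-methylbutyl)-7-methoxy-2-methyl-4H-chromen-4-one
Product: 8 5-(benzyloxy)-3-(3-hydroxy-3-methylbutyl)-7-methoxy-4-oxo-4H-chromene-2-carbaldehyde
Conditions: SeO2 (1.5 equiv), 1,4-dioxane, 100 °C
Reagents that add atoms: selenium dioxide, O=[Se]=O
Why: Riley oxidation: the C2 methyl is the γ-position of the pyrone vinylogous ester and enolises toward SeO2, whereas the C3 methylene is not conjugated with the carbonyl, and with the prenyl double bond already hydrated no competing allylic site is left; a seven-membered lactol between the aldehyde and the tertiary alcohol would stay in equilibrium with 8 and react on as the aldehyde.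

Step 6
Reactants: 8 5-(benzyloxy)-3-(3-hydroxy-3-methylbutyl)-7-methoxy-4-oxo-4H-chromene-2-carbaldehyde
Product: 9 5-(benzyloxy)-2-ethynyl-3-(3-hydroxy-3-methylbutyl)-7-methoxy-4H-chromen-4-one
Conditions: MeC(O)C(N2)P(O)(OMe)2 (1.3 equiv), K2CO3 (2 equiv), MeOH, 0 °C → rt
Reagents that add atoms: dimethyl (1-diazo-2-oxopropyl)phosphonate, CC(=O)C(=[N+]=[N-])P(=O)(OC)OC
Why: Ohira–Bestmann variant of the Seyferth–Gilbert homologation: methanolysis of the acetyl group releases the diazomethylphosphonate anion, which adds to the aldehyde and eliminates phosphate; loss of N2 and a 1,2-hydrogen shift in the alkylidene carbene give the terminal alkyne, the carbonate base at 0 °C being mild enough for the pyrone and the tertiary alcohol a spectator.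

Step 7
Reactants: 9 5-(benzyloxy)-2-ethynyl-3-(3-hydroxy-3-methylbutyl)-7-methoxy-4H-chromen-4-one; 10 but-3-yn-2-one
Product: 11 5-(benzyloxy)-2-ethynyl-7-methoxy-3-(3-methyl-3-{[(1E)-3-oxobut-1-en-1-yl]oxy}butyl)-4H-chromen-4-one
Conditions: 10 (2 equiv), PMe3 (10 mol %, added last), CH2Cl2, 0 °C → rt
Reagents that add atoms: none
Why: Phosphine-catalysed oxa-Michael addition: PMe3 adds to 10, the phosphonium allenolate deprotonates the tertiary alcohol and the alkoxide adds to a further molecule of 10 with release of the catalyst, giving the thermodynamically preferred (E)-β-alkoxy enone; selectivity rests on 10 being a far stronger acceptor than the ethynylpyrone of 9, whose alkyne is only vinylogously activated and damped by the ring oxygen.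

Step 8
Reactants: 11 5-(benzyloxy)-2-ethynyl-7-methoxy-3-(3-methyl-3-{[(1E)-3-oxobut-1-en-1-yl]oxy}butyl)-4H-chromen-4-one
Product: 12 5-(benzyloxy)-3-[3-({(1E)-3-[(tert-butyldimethylsilyl)oxy]buta-1,3-dien-1-yl}oxy)-3-methylbutyl]-2-ethynyl-7-methoxy-4H-chromen-4-one
Conditions: TBSOTf (1.3 equiv), Et3N (2.5 equiv), Et2O, −78 → 0 °C; pentane extraction, filtration through Et3N-deactivated silica; used at once
Reagents that add atoms: tert-butyldimethylsilyl trifluoromethanesulfonate, CC(C)(C)[Si](C)(C)OS(=O)(=O)C(F)(F)F
Why: Soft enolisation: the silyl triflate activates the methyl ketone and Et3N removes a proton from the methyl group, the only enolisable position, so the 2-silyloxydiene forms with the (E)-enol ether unchanged, which is the standard way to 1-alkoxy-3-silyloxybutadienes; any silylation of the pyrone carbonyl is reversed on work-up and the terminal alkyne is not silylated under these conditions.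

Step 9
Reactants: 12 5-(benzyloxy)-3-[3-({(1E)-3-[(tert-butyldimethylsilyl)oxy]buta-1,3-dien-1-yl}oxy)-3-methylbutyl]-2-ethynyl-7-methoxy-4H-chromen-4-one
Product: 14 5-O-benzyl-4'-O-(tert-butyldimethylsilyl)cyclointegrin, via cyclohexadiene cycloadduct 13 (not isolated)
Conditions: PhMe (0.005 M), 2,6-di-tert-butyl-4-methylpyridine (0.2 equiv), sealed tube, 120 °C; then DDQ (1.2 equiv), 0 °C → rt, 15 min; filtration through basic alumina
Reagents that add atoms: none
Why: On heating, the diene of 12 adopts the s-cis form and adds across the π bond of the ethynyl group that is conjugated with the pyrone in a concerted, asynchronous normal-demand [4+2]: the CH2 terminus beside the silyloxy carbon, the nucleophilic end, bonds to the electrophilic terminal alkyne carbon (C5'–C6') while the alkoxy-bearing terminus bonds to the internal alkyne carbon (C1'–C2'), giving the 1,4-cyclohexadiene 13. The closest known reaction type is the Diels–Alder reaction of 1-alkoxy-3-silyloxybutadienes with acetylenic acceptors followed by aromatisation, here in its intramolecular type 1 form. Ring B closes as the six-membered cycloadduct ring, and ring D closes as the eight-membered tether ring of the same cycloaddition (diene attached through its C1 oxygen), helped by the cis C2=C3 bond that holds both tether ends on one edge of the pyrone and by the gem-dimethyl group (Thorpe–Ingold effect). DDQ then abstracts hydride from C2'–H, the doubly allylic position whose cation is stabilised by both oxygens, and the arenium ion loses the C5' proton to give the arene of 14 with both oxygens in place. No stereocentre remains: the one stereocentre of 13 (C2', formed as a racemate) is erased by the dehydrogenation, and the only geometric requirement, the (E)-enol ether that places the tether on the outer side of the s-cis diene, is set in step 7. Regioselectivity is secured twice, since the tether allows only the C2'-to-C1' mode and the polarisation of diene and vinylogous ynone favours the same mode. Intramolecular reaction is secured by high dilution, and retention of the C2' oxygen by keeping 13 in a neutral, aprotic medium buffered by a hindered pyridine, so that neither acid-induced ionisation nor base-induced 1,4-elimination of the tertiary alkoxide can occur before DDQ is added cold to the same flask.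

Step 10
Reactants: 14 5-O-benzyl-4'-O-(tert-butyldimethylsilyl)cyclointegrin
Product: 15 5-O-benzylcyclointegrin
Conditions: Bu4NF (1.2 equiv), AcOH (1.2 equiv), THF, 0 °C
Reagents that add atoms: none
Why: Fluoride attacks silicon (strong Si–F bond) and releases the 4'-phenol; AcOH buffers the medium so that neither the pyrone nor the new phenoxide sees basic fluoride, and the benzyl ether and the tertiary alkyl aryl ether are inert.

Step 11
Reactants: 15 5-O-benzylcyclointegrin
Product: 16 cyclointegrin
Conditions: H2 (1 atm), Pd/C (10 %), EtOAc–MeOH, rt
Reagents that add atoms: none
Why: Hydrogenolysis of the benzylic C–O bond on palladium at room temperature; the tetrasubstituted pyrone double bond, the arenes and the tertiary alkyl aryl ether are not reduced, and the neutral medium avoids acid-induced opening of ring D.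

## Compound list

1 | 1-(2,6-dihydroxy-4-methoxyphenyl)ethan-1-one (2',6'-dihydroxy-4'-methoxyacetophenone) | CC(=O)c1c(O)cc(OC)cc1O | starting material
2 | 1-[2-(benzyloxy)-6-hydroxy-4-methoxyphenyl]ethan-1-one | CC(=O)c1c(O)cc(OC)cc1OCc1ccccc1 | intermediate
3 | 1-bromo-3-methylbut-2-ene (prenyl bromide) | CC(C)=CCBr | starting material
4 | dilithium phenoxide–enolate dianion of 2 | [Li+].[Li+].C=C([O-])c1c([O-])cc(OC)cc1OCc1ccccc1 | intermediate
5 | 1-[2-(benzyloxy)-6-hydroxy-4-methoxyphenyl]-5-methylhex-4-en-1-one | CC(C)=CCCC(=O)c1c(O)cc(OC)cc1OCc1ccccc1 | intermediate
6 | 5-(benzyloxy)-7-methoxy-2-methyl-3-(3-methylbut-2-en-1-yl)-4H-chromen-4-one | COc1cc(OCc2ccccc2)c2c(=O)c(CC=C(C)C)c(C)oc2c1 | intermediate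
7 | 5-(benzyloxy)-3-(3-hydroxy-3-methylbutyl)-7-methoxy-2-methyl-4H-chromen-4-one | COc1cc(OCc2ccccc2)c2c(=O)c(CCC(C)(C)O)c(C)oc2c1 | intermediate
8 | 5-(benzyloxy)-3-(3-hydroxy-3-methylbutyl)-7-methoxy-4-oxo-4H-chromene-2-carbaldehyde | COc1cc(OCc2ccccc2)c2c(=O)c(CCC(C)(C)O)c(C=O)oc2c1 | intermediate
9 | 5-(benzyloxy)-2-ethynyl-3-(3-hydroxy-3-methylbutyl)-7-methoxy-4H-chromen-4-one | COc1cc(OCc2ccccc2)c2c(=O)c(CCC(C)(C)O)c(C#C)oc2c1 | intermediate
10 | but-3-yn-2-one | CC(=O)C#C | starting material
11 | 5-(benzyloxy)-2-ethynyl-7-methoxy-3-(3-methyl-3-{[(1E)-3-oxobut-1-en-1-yl]oxy}butyl)-4H-chromen-4-one | COc1cc(OCc2ccccc2)c2c(=O)c(CCC(C)(C)O/C=C/C(C)=O)c(C#C)oc2c1 | intermediate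
12 | 5-(benzyloxy)-3-[3-({(1E)-3-[(tert-butyldimethylsilyl)oxy]buta-1,3-dien-1-yl}oxy)-3-methylbutyl]-2-ethynyl-7-methoxy-4H-chromen-4-one | COc1cc(OCc2ccccc2)c2c(=O)c(CCC(C)(C)O/C=C/C(=C)O[Si](C)(C)C(C)(C)C)c(C#C)oc2c1 | intermediate
13 | 2',5'-dihydro derivative of 14: ring B a 1,4-cyclohexadiene (C1'=C6' and C3'=C4'), sp3 C2' bearing H and the ring D oxygen, sp3 C5'H2; racemic at C2' | COc1cc(OCc2ccccc2)c2c(=O)c3c(oc2c1)C1=CCC(O[Si](C)(C)C(C)(C)C)=CC1OC(C)(C)CC3 | intermediate
14 | 5-O-benzyl-4'-O-(tert-butyldimethylsilyl)cyclointegrin | COc1cc(OCc2ccccc2)c2c(=O)c3c(oc2c1)-c1ccc(O[Si](C)(C)C(C)(C)C)cc1OC(C)(C)CC3 | intermediate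
15 | 5-O-benzylcyclointegrin | COc1cc(OCc2ccccc2)c2c(=O)c3c(oc2c1)-c1ccc(O)cc1OC(C)(C)CC3 | intermediate
16 | cyclointegrin | COc1cc(O)c2c(=O)c3c(oc2c1)-c1ccc(O)cc1OC(C)(C)CC3 | target

## Step count and least certain steps

Total step count: 11. Longest linear sequence: 11 steps (the route is linear; 3 and 10 are bought).

Step 9 (key step). The most likely failure is loss of the tertiary alkoxide from the cycloadduct by 1,4-elimination during the long heating, before the oxidant is present; this rearomatises ring B without its C2' oxygen and reopens ring D. The second is a cycloaddition so slow, because of the eight-membered tether ring, that hydrolysis of the diene or intermolecular addition takes over. The fallback sets out from 9 and returns at 15, closing ring B and ring D in separate operations. 9 would be heated in toluene with an excess of 1-methoxy-1,3-bis(trimethylsilyloxy)buta-1,3-diene. This intermolecular Diels–Alder reaction has the same regiochemical bias, and its adduct carries a ketal carbon at C2', so that acidic work-up (loss of methanol and of the silyl groups) aromatises it without any oxidant to 5-(benzyloxy)-2-(2,4-dihydroxyphenyl)-3-(3-hydroxy-3-methylbutyl)-7-methoxy-4H-chromen-4-one F1. Ring D would then be closed by acid-catalysed cycloetherification (Amberlyst 15 or catalytic TsOH, toluene, removal of water), in which the tertiary carbocation of the side chain is captured by the 2'-hydroxyl, the only phenol within reach, to give 15; the closure is reversible and is driven by the removal of water.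

Step 7. The likely failure is diversion of the nucleophilic catalyst or of the alkoxide to the ethynylpyrone (conjugate addition at the alkyne terminus or at C2), together with oligomerisation of 10 outrunning addition of the hindered tertiary alcohol. The fallback sets out from 9 and returns at 11 without any nucleophile: acid-catalysed trans-etherification of 9 with (E)-4-methoxybut-3-en-2-one (pyridinium p-toluenesulfonate, toluene, 4 Å molecular sieves, 60 °C), an addition–elimination at the β-carbon of the vinylogous ester driven by removal of methanol. It makes no compound beyond those of the route.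

Step 6. The likely failure is conjugate addition of methanol or methoxide to the newly formed ethynylpyrone, or attack at C2 with opening of the pyrone, under the basic methanolic conditions. The fallback sets out from 8 and returns at 9 by an aprotic three-stage Corey–Fuchs-type sequence free of alkoxide and organolithium. Dibromo-olefination (CBr4, PPh3, Zn, CH2Cl2; zinc scavenges the bromophosphonium species and spares the tertiary alcohol) would give 5-(benzyloxy)-2-(2,2-dibromoethenyl)-3-(3-hydroxy-3-methylbutyl)-7-methoxy-4H-chromen-4-one F2. Pd(PPh3)4-catalysed hydrodebromination with Bu3SnH removes the bromine trans to the pyrone and would give 5-(benzyloxy)-2-[(Z)-2-bromoethenyl]-3-(3-hydroxy-3-methylbutyl)-7-methoxy-4H-chromen-4-one F3. DBU then effects anti-elimination of HBr to 9.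

Step 5. The likely failures are over-oxidation to the carboxylic acid, incomplete conversion, and acid-induced dehydration of the tertiary alcohol at 100 °C. The fallback sets out from 7 and returns at 8 without selenium. Condensation of the vinylogously acidic C2 methyl group with N,N-dimethylformamide dimethyl acetal (neat, 120 °C) would give 5-(benzyloxy)-2-[(E)-2-(dimethylamino)ethenyl]-3-(3-hydroxy-3-methylbutyl)-7-methoxy-4H-chromen-4-one F4, and oxidative cleavage of the enamine double bond with NaIO4 (THF–H2O, rt) would give 8.

Step 2. The likely failures are O-alkylation of the phenoxide and double alkylation after proton exchange between the product and unreacted dianion. The fallback sets out from 2 and returns at 6, replacing steps 2 and 3 by alkylation of a far more acidic carbon. Claisen condensation of 2 with ethyl acetate (NaH, THF, reflux) would give 1-[2-(benzyloxy)-6-hydroxy-4-methoxyphenyl]butane-1,3-dione F5. C-prenylation at the central carbon (K2CO3, 3, acetone) would give 1-[2-(benzyloxy)-6-hydroxy-4-methoxyphenyl]-2-(3-methylbut-2-en-1-yl)butane-1,3-dione F6 (racemic; the stereocentre is lost in the next stage), and mild acid cyclodehydration (catalytic TsOH, toluene, 60 °C) would give 6.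

## Further compounds

F1 | step 9 | 5-(benzyloxy)-2-(2,4-dihydroxyphenyl)-3-(3-hydroxy-3-methylbutyl)-7-methoxy-4H-chromen-4-one | COc1cc(OCc2ccccc2)c2c(=O)c(CCC(C)(C)O)c(-c3ccc(O)cc3O)oc2c1
F0 | step 7 | none | none
F2 | step 6 | 5-(benzyloxy)-2-(2,2-dibromoethenyl)-3-(3-hydroxy-3-methylbutyl)-7-methoxy-4H-chromen-4-one | COc1cc(OCc2ccccc2)c2c(=O)c(CCC(C)(C)O)c(C=C(Br)Br)oc2c1
F3 | step 6 | 5-(benzyloxy)-2-[(Z)-2-bromoethenyl]-3-(3-hydroxy-3-methylbutyl)-7-methoxy-4H-chromen-4-one | COc1cc(OCc2ccccc2)c2c(=O)c(CCC(C)(C)O)c(/C=C\Br)oc2c1
F4 | step 5 | 5-(benzyloxy)-2-[(E)-2-(dimethylamino)ethenyl]-3-(3-hydroxy-3-methylbutyl)-7-methoxy-4H-chromen-4-one | COc1cc(OCc2ccccc2)c2c(=O)c(CCC(C)(C)O)c(/C=C/N(C)C)oc2c1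
F5 | step 2 | 1-[2-(benzyloxy)-6-hydroxy-4-methoxyphenyl]butane-1,3-dione | CC(=O)CC(=O)c1c(O)cc(OC)cc1OCc1ccccc1
F6 | step 2 | 1-[2-(benzyloxy)-6-hydroxy-4-methoxyphenyl]-2-(3-methylbut-2-en-1-yl)butane-1,3-dione (racemic) | CC(=O)C(CC=C(C)C)C(=O)c1c(O)cc(OC)cc1OCc1ccccc1
A1 | alternative 1 | [9-(benzyloxy)-2,2-dimethyl-6-(pyrrolidin-1-yl)-2H-1-benzoxocin-5-yl][2,6-bis(benzyloxy)-4-methoxyphenyl]methanone | CC1(C)/C=C\C(C(=O)c2c(OCc3ccccc3)cc(OC)cc2OCc2ccccc2)=C(N2CCCC2)/c2ccc(OCc3ccccc3)cc2O1
A2 | alternative 1 | 1-[7-(benzyloxy)-2,2-dimethyl-2H-chromen-4-yl]pyrrolidine | CC1(C)C=C(N2CCCC2)c2ccc(OCc3ccccc3)cc2O1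
A3 | alternative 1 | 1-[2,6-bis(benzyloxy)-4-methoxyphenyl]prop-2-yn-1-one | C#CC(=O)c1c(OCc2ccccc2)cc(OC)cc1OCc1ccccc1
A4 | alternative 2 | 4'-O-benzyl-7-O-demethylcyclointegrin | Oc1cc(O)c2c(=O)c3c(oc2c1)-c1ccc(OCc2ccccc2)cc1OC(C)(C)CC3
A5 | alternative 2 | methyl 7-[9-(benzyloxy)-2,2-dimethyl-6-oxo-3,4,5,6-tetrahydro-2H-1-benzoxocin-5-yl]-3,5,7-trioxoheptanoate (racemic) | COC(=O)CC(=O)CC(=O)CC(=O)C1CCC(C)(C)Oc2cc(OCc3ccccc3)ccc2C1=O
A6 | alternative 2 | 9-(benzyloxy)-2,2-dimethyl-3,4,5,6-tetrahydro-2H-1-benzoxocin-6-one | CC1(C)CCCC(=O)c2ccc(OCc3ccccc3)cc2O1
A7 | alternative 3 | 5-[2,6-bis(benzyloxy)-4-methoxybenzoyl]-9-(benzyloxy)-2,2-dimethyl-3,4,5,6-tetrahydro-2H-1-benzoxocin-6-one (racemic) | COc1cc(OCc2ccccc2)c(C(=O)C2CCC(C)(C)Oc3cc(OCc4ccccc4)ccc3C2=O)c(OCc2ccccc2)c1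
A8 | alternative 3 | 1,3-bis(benzyloxy)-2-iodo-5-methoxybenzene | COc1cc(OCc2ccccc2)c(I)c(OCc2ccccc2)c1
A9 | alternative 3 | carbon monoxide | [C-]#[O+]
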